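**Retrosynthetic overview**

1. Target 18 ⇐ diene 16: both oxiranes are installed last, from the outer faces of the (E,E)-cyclodecadiene; 16 ⇐ 15 by acylation of the C8 hydroxyl.
2. 15 ⇐ acyclic β-iodo-enoate aldehyde 12 by forming C6–C7: the enoate β-carbon C7, by nature an acceptor, is used as a donor (alkenylchromium = β-acylvinyl anion, an sp2 homoenolate) against the C6 aldehyde carbon. This one event closes the ten-membered carbocycle and then the butenolide.
3. 12 ⇐ γ-hydroxy ynoate 7 by iodide/formaldehyde addition across the triple bond (C7–I and C13), then adjustment of C6 to the aldehyde.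
4. 7 ⇐ aldehyde 5 + methyl propiolate 6; the asymmetric alkynylation sets C8, the only centre made with an external chiral reagent.
5. 5 ⇐ geraniol 1 (C1–C6, C9, C10, C14, C15) + CO (C8). Ring order: carbocycle, lactone, oxirane C1–C10, oxirane C4–C5.

Assumption: atoms carry germacrane numbers (C6 lactone carbinol, C8 ester carbinol, C12 lactone carbonyl, C13 CH2OAc); the target is the (1R,4R,5R,6S,8S,10R) isomer written in the SMILES.

**Route**

Step 1
Reactants: 1 geraniol
Product: 2 geranyl TBS ether (tert-butyl{[(2E)-3,7-dimethylocta-2,6-dien-1-yl]oxy}dimethylsilane)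
Conditions: TBSCl, imidazole, DMF, 0 °C to rt
Reagents that add atoms: tert-butyldimethylsilyl chloride CC(C)(C)[Si](C)(C)Cl
Why: Imidazole-promoted silylation of the primary allylic alcohol masks the future C6 oxygen through the organometallic steps and creates no stereocentre.

Step 2
Reactants: 2 geranyl TBS ether
Product: 3 (2E,6E)-8-[(tert-butyldimethylsilyl)oxy]-2,6-dimethylocta-2,6-dien-1-ol
Conditions: SeO2 (0.3 equiv), t-BuOOH (3 equiv), salicylic acid (0.1 equiv), CH2Cl2, rt
Reagents that add atoms: tert-butyl hydroperoxide CC(C)(C)OO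
Why: Catalytic SeO2/t-BuOOH allylic oxidation (ene reaction then [2,3]-sigmatropic shift) hydroxylates the E-methyl of the terminal gem-dimethyl olefin, the olefin next to the silyl ether being deactivated, so the E geometry of the later C1=C10 olefin is kept.

Step 3
Reactants: 3 (2E,6E)-8-[(tert-butyldimethylsilyl)oxy]-2,6-dimethylocta-2,6-dien-1-ol
Product: 4 tert-butyl{[(2E,6E)-8-bromo-3,7-dimethylocta-2,6-dien-1-yl]oxy}dimethylsilane
Conditions: CBr4, PPh3, CH2Cl2, 0 °C
Reagents that add atoms: carbon tetrabromide BrC(Br)(Br)Br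
Why: Appel bromination converts the primary allylic alcohol to the bromide by SN2 without allylic shift or loss of olefin geometry.

Step 4
Reactants: 4 tert-butyl{[(2E,6E)-8-bromo-3,7-dimethylocta-2,6-dien-1-yl]oxy}dimethylsilane
Product: 5 (3E,7E)-9-[(tert-butyldimethylsilyl)oxy]-3,7-dimethylnona-3,7-dienal
Conditions: Pd(PPh3)4 (4 mol %), CO (3 atm), Bu3SnH (1.1 equiv, slow addition), THF, 50 °C
Reagents that add atoms: carbon monoxide [C-]#[O+]
Why: Stille-type reductive carbonylation (oxidative addition of the allyl bromide to zerovalent palladium, CO insertion, hydride transfer from tin) formylates the less substituted allyl terminus with retention of the E olefin and supplies C8 as a β,γ-unsaturated aldehyde.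

Step 5
Reactants: 5 (3E,7E)-9-[(tert-butyldimethylsilyl)oxy]-3,7-dimethylnona-3,7-dienal; 6 methyl propiolate (3 equiv)
Product: 7 methyl (4S,6E,10E)-12-[(tert-butyldimethylsilyl)oxy]-4-hydroxy-6,10-dimethyldodeca-6,10-dien-2-ynoate
Conditions: Me2Zn (3 equiv), (R,R)-ProPhenol ligand (2,6-bis{[(R)-2-(hydroxydiphenylmethyl)pyrrolidin-1-yl]methyl}-4-methylphenol, 20 mol %), Ph3P=O (40 mol %), toluene, 4 °C
Reagents that add atoms: none
Why: Zinc/ProPhenol-catalysed asymmetric alkynylation of the aldehyde (Trost) should add the propiolate alkyne to the Re face and set C8 as S; I assign the (R,R) ligand by analogy with its known alkynylations and would switch to the (S,S) ligand if a Mosher check shows the opposite sense.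

Step 6
Reactants: 7 methyl (4S,6E,10E)-12-[(tert-butyldimethylsilyl)oxy]-4-hydroxy-6,10-dimethyldodeca-6,10-dien-2-ynoate
Product: 9 methyl (2Z,4S,6E,10E)-12-[(tert-butyldimethylsilyl)oxy]-4-hydroxy-2-(hydroxymethyl)-3-iodo-6,10-dimethyldodeca-2,6,10-trienoate, via magnesium iodoallenolate 8 (not isolated)
Conditions: MgI2 (2.2 equiv), CH2O (5 equiv, monomer in THF), CH2Cl2, −20 to 0 °C
Reagents that add atoms: magnesium iodide [Mg+2].[I-].[I-]; formaldehyde C=O
Why: Proposed new method: iodide conjugate addition to the ynoate gives allenolate 8, which is hydroxymethylated at C11 by formaldehyde (iodo-aldol of the halo-Baylis–Hillman type, known for propiolates with MgI2, here on a γ-hydroxy internal ynoate), the magnesium-bound C8 oxygen delivering formaldehyde on its own side and anti to iodine so that iodine ends cis to the ester (2Z), while any 2E isomer lactonises onto the C8 hydroxyl and is separated.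

Step 7
Reactants: 9 methyl (2Z,4S,6E,10E)-12-[(tert-butyldimethylsilyl)oxy]-4-hydroxy-2-(hydroxymethyl)-3-iodo-6,10-dimethyldodeca-2,6,10-trienoate
Product: 10 methyl (2Z,4S,6E,10E)-2-(acetoxymethyl)-12-[(tert-butyldimethylsilyl)oxy]-4-hydroxy-3-iodo-6,10-dimethyldodeca-2,6,10-trienoate
Conditions: AcCl (1.05 equiv), 2,4,6-collidine, CH2Cl2, −78 °C
Reagents that add atoms: acetyl chloride CC(Cl)=O
Why: Kinetically selective acylation of the primary allylic hydroxyl over the hindered secondary one with acetyl chloride and collidine at low temperature installs the C13 acetate.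

Step 8
Reactants: 10 methyl (2Z,4S,6E,10E)-2-(acetoxymethyl)-12-[(tert-butyldimethylsilyl)oxy]-4-hydroxy-3-iodo-6,10-dimethyldodeca-2,6,10-trienoate
Product: 11 methyl (2Z,4S,6E,10E)-2-(acetoxymethyl)-4,12-dihydroxy-3-iodo-6,10-dimethyldodeca-2,6,10-trienoate
Conditions: HF·pyridine, pyridine, THF, 0 °C
Reagents that add atoms: none
Why: Fluoride-mediated cleavage of the primary TBS ether under buffered conditions leaves acetate, methyl ester and vinyl iodide untouched.

Step 9
Reactants: 11 methyl (2Z,4S,6E,10E)-2-(acetoxymethyl)-4,12-dihydroxy-3-iodo-6,10-dimethyldodeca-2,6,10-trienoate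
Product: 12 methyl (2Z,4S,6E,10E)-2-(acetoxymethyl)-4-hydroxy-3-iodo-6,10-dimethyl-12-oxododeca-2,6,10-trienoate
Conditions: PhI(OAc)2 (1.2 equiv), TEMPO (2,2,6,6-tetramethylpiperidin-1-oxyl, 10 mol %), CH2Cl2, rt
Reagents that add atoms: none
Why: Oxoammonium (TEMPO/PhI(OAc)2) oxidation is selective for the primary allylic alcohol over the secondary C8 alcohol and gives the E enal without isomerisation.

Step 10
Reactants: 12 methyl (2Z,4S,6E,10E)-2-(acetoxymethyl)-4-hydroxy-3-iodo-6,10-dimethyl-12-oxododeca-2,6,10-trienoate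
Product: 15 13-acetoxy-8α-hydroxygermacra-1(10)E,4E,7(11)-trien-12,6α-olide (6R,8S), via alkenylchromium dichloride 13 (not isolated), via macrocyclic hydroxy ester 14 (not isolated)
Conditions: CrCl2 (10 equiv), NiCl2 (0.2 equiv), degassed DMSO–THF (3:1), rt, 12 added by syringe pump over 12 h (final 2 mM); aq NH4Cl work-up
Reagents that add atoms: none
Why: Proposed new method: a Nozaki–Hiyama–Kishi reaction run as ring closure with lactonisation, in which zerovalent nickel inserts into the activated C7–I bond and transmetalation gives alkenylchromium 13, whose acrylate β-carbon (normally an acceptor) acts as a donor and adds 1,2 to the C6 enal to close the ten-membered ring as 14 before the chromium alkoxide attacks the cis ester to form the butenolide (closest known reactions: CrCl2/NiCl2 coupling of (Z)-β-iodoacrylates with aldehydes to butenolides, and divalent-chromium closure of the germacrane ring at C6–C7 with 2-(bromomethyl)acrylates), C6 being set relative to C8 because the C8 hydroxyl is expected to lie in the enoate plane (low 1,3-allylic strain, hydrogen bond to the C13 acetate) so that C9 and C5 close on one face and H-6 and H-8 end up cis; this facial preference is a model prediction and is the main uncertainty of the route.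

Step 11
Reactants: 15 13-acetoxy-8α-hydroxygermacra-1(10)E,4E,7(11)-trien-12,6α-olide
Product: 16 13-acetoxy-8α-(isobutyryloxy)germacra-1(10)E,4E,7(11)-trien-12,6α-olide (6R,8S)
Conditions: (i-PrCO)2O (1.5 equiv), Et3N, DMAP (4-dimethylaminopyridine, 10 mol %), CH2Cl2, 0 °C to rt
Reagents that add atoms: isobutyric anhydride CC(C)C(=O)OC(=O)C(C)C
Why: DMAP-catalysed acylation of the single remaining hydroxyl (C8) with isobutyric anhydride proceeds with retention at C8.

Step 12
Reactants: 16 13-acetoxy-8α-(isobutyryloxy)germacra-1(10)E,4E,7(11)-trien-12,6α-olide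
Product: 18 13-acetoxy-1β,10α:4α,5β-diepoxy-8α-(isobutyryloxy)germacr-7(11)-en-12,6α-olide (CNP0191378.1), via monoepoxide 17 (not isolated)
Conditions: DMDO (2.5 equiv, acetone solution), CH2Cl2, −20 to 0 °C
Reagents that add atoms: dimethyldioxirane CC1(C)OO1
Why: Electrophilic epoxidation with the neutral dioxirane attacks the two electron-rich trisubstituted E olefins (C1=C10 first, giving 17) from the outer faces of the crown conformer in which both methyl groups are syn, which gives the 1β,10α and 4α,5β oxiranes (1R,10R,4R,5R) as in the epoxidation of related germacranolides such as parthenolide, while the electron-poor butenolide olefin is inert and the absence of acid avoids transannular cyclisation.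

**Compound list**

1 | geraniol [(2E)-3,7-dimethylocta-2,6-dien-1-ol] | CC(C)=CCC/C(C)=C/CO | starting material
2 | geranyl TBS ether [tert-butyl{[(2E)-3,7-dimethylocta-2,6-dien-1-yl]oxy}dimethylsilane] | CC(C)=CCC/C(C)=C/CO[Si](C)(C)C(C)(C)C | intermediate
3 | (2E,6E)-8-[(tert-butyldimethylsilyl)oxy]-2,6-dimethylocta-2,6-dien-1-ol | OC/C(C)=C/CC/C(C)=C/CO[Si](C)(C)C(C)(C)C | intermediate
4 | tert-butyl{[(2E,6E)-8-bromo-3,7-dimethylocta-2,6-dien-1-yl]oxy}dimethylsilane | BrC/C(C)=C/CC/C(C)=C/CO[Si](C)(C)C(C)(C)C | intermediate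
5 | (3E,7E)-9-[(tert-butyldimethylsilyl)oxy]-3,7-dimethylnona-3,7-dienal | O=CC/C(C)=C/CC/C(C)=C/CO[Si](C)(C)C(C)(C)C | intermediate
6 | methyl propiolate (methyl prop-2-ynoate) | COC(=O)C#C | starting material
7 | methyl (4S,6E,10E)-12-[(tert-butyldimethylsilyl)oxy]-4-hydroxy-6,10-dimethyldodeca-6,10-dien-2-ynoate | COC(=O)C#C[C@@H](O)C/C(C)=C/CC/C(C)=C/CO[Si](C)(C)C(C)(C)C | intermediate
8 | magnesium iodide allenolate formed from 7 by iodide addition at C3 of the ynoate (germacrane C7) | COC([O-])=C=C(I)[C@@H](O)C/C(C)=C/CC/C(C)=C/CO[Si](C)(C)C(C)(C)C.[Mg+2].[I-] | intermediate (not isolated)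
9 | methyl (2Z,4S,6E,10E)-12-[(tert-butyldimethylsilyl)oxy]-4-hydroxy-2-(hydroxymethyl)-3-iodo-6,10-dimethyldodeca-2,6,10-trienoate | COC(=O)/C(CO)=C(\I)[C@@H](O)C/C(C)=C/CC/C(C)=C/CO[Si](C)(C)C(C)(C)C | intermediate
10 | methyl (2Z,4S,6E,10E)-2-(acetoxymethyl)-12-[(tert-butyldimethylsilyl)oxy]-4-hydroxy-3-iodo-6,10-dimethyldodeca-2,6,10-trienoate | COC(=O)/C(COC(C)=O)=C(\I)[C@@H](O)C/C(C)=C/CC/C(C)=C/CO[Si](C)(C)C(C)(C)C | intermediate
11 | methyl (2Z,4S,6E,10E)-2-(acetoxymethyl)-4,12-dihydroxy-3-iodo-6,10-dimethyldodeca-2,6,10-trienoate | COC(=O)/C(COC(C)=O)=C(\I)[C@@H](O)C/C(C)=C/CC/C(C)=C/CO | intermediate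
12 | methyl (2Z,4S,6E,10E)-2-(acetoxymethyl)-4-hydroxy-3-iodo-6,10-dimethyl-12-oxododeca-2,6,10-trienoate | COC(=O)/C(COC(C)=O)=C(\I)[C@@H](O)C/C(C)=C/CC/C(C)=C/C=O | intermediate
13 | alkenylchromium dichloride: compound 12 with CrCl2 in place of iodine at C3 (2Z kept) | COC(=O)/C(COC(C)=O)=C(\[Cr](Cl)Cl)[C@@H](O)C/C(C)=C/CC/C(C)=C/C=O | intermediate (not isolated)
14 | methyl (2Z)-3-acetoxy-2-[(2R,3E,7E,10S)-2,10-dihydroxy-4,8-dimethylcyclodeca-3,7-dien-1-ylidene]propanoate (present as its chromium alkoxide) | COC(=O)/C(COC(C)=O)=C1\[C@H](O)/C=C(C)/CC/C=C(C)/C[C@@H]1O | intermediate (not isolated)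
15 | 13-acetoxy-8α-hydroxygermacra-1(10)E,4E,7(11)-trien-12,6α-olide; [(4S,6E,10E,11aR)-4-hydroxy-6,10-dimethyl-2-oxo-2,4,5,8,9,11a-hexahydrocyclodeca[b]furan-3-yl]methyl acetate | CC(=O)OCC1=C2[C@@H](O)C/C(C)=C/CC/C(C)=C/[C@H]2OC1=O | intermediate
16 | 13-acetoxy-8α-(isobutyryloxy)germacra-1(10)E,4E,7(11)-trien-12,6α-olide; (4S,6E,10E,11aR)-3-(acetoxymethyl)-6,10-dimethyl-2-oxo-2,4,5,8,9,11a-hexahydrocyclodeca[b]furan-4-yl 2-methylpropanoate | CC(=O)OCC1=C2[C@@H](OC(=O)C(C)C)C/C(C)=C/CC/C(C)=C/[C@H]2OC1=O | intermediate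
17 | 13-acetoxy-1β,10α-epoxy-8α-(isobutyryloxy)germacra-4E,7(11)-dien-12,6α-olide (1R,6R,8S,10R) | CC(=O)OCC1=C2[C@@H](OC(=O)C(C)C)C[C@@]3(C)O[C@@H]3CC/C(C)=C/[C@H]2OC1=O | intermediate (not isolated)
18 | CNP0191378.1: 13-acetoxy-1β,10α:4α,5β-diepoxy-8α-(isobutyryloxy)germacr-7(11)-en-12,6α-olide (1R,4R,5R,6S,8S,10R) | CC(=O)OCC1=C2[C@@H](OC(=O)C(C)C)C[C@@]3(C)O[C@@H]3CC[C@@]3(C)O[C@@H]3[C@H]2OC1=O | target

**Step count and risks**

Total step count: 12. Longest linear sequence: 12 steps, from geraniol 1 (methyl propiolate 6 is bought).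

The three steps most likely to fail are steps 10, 6 and 12.

Step 10 (ring closure with lactonisation): the C6/C8 relationship rests on a conformational model, and the other C6 epimer may dominate. In that case the C8 centre is entered in the opposite sense and inverted at the end. The fallback sets out from aldehyde 5: alkynylation with the (S,S) ligand gives methyl (4R,6E,10E)-12-[(tert-butyldimethylsilyl)oxy]-4-hydroxy-6,10-dimethyldodeca-6,10-dien-2-ynoate F1. The operations of steps 6 to 9 then give the 4R iodo diol F2, the 4R monoacetate F3, the 4R primary alcohol F4 and the 4R enal F5. CrCl2/NiCl2 closure of this series, now with the 6,8-trans preference working in the useful sense, delivers 13-acetoxy-8β-hydroxygermacra-1(10)E,4E,7(11)-trien-12,6α-olide F6 with C6 as in the target. Mitsunobu esterification (isobutyric acid, PPh3, diisopropyl azodicarboxylate, toluene, 0 °C) inverts C8 and installs the ester in one operation, and the route is rejoined at 16.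

Step 6 (iodide/formaldehyde addition): the geometry of the tetrasubstituted olefin is not secured by precedent, and the 2E isomer may be favoured. The fallback sets out from 7 and delivers C13 from the C8 oxygen through a tether. Chloromethyl chloroformate and pyridine give the chloromethyl carbonate F7. MgI2 in CH2Cl2 adds iodide at C7, and the allenolate is C-alkylated by the tethered chloromethyl group to the seven-membered cyclic carbonate F8, in which C13 must be cis to C8 and iodine cis to the ester. Brief methanolysis (K2CO3 cat., MeOH, 0 °C) frees the diol, and the route is rejoined at 9.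

Step 12 (double epoxidation): two olefin faces and four centres depend on ring conformation, and the C4–C5 olefin next to the lactone oxygen is the less reliable one. The fallback sets that oxirane by reagent control before ring closure and sets out from allylic alcohol 11. Sharpless epoxidation (Ti(OiPr)4, D-(−)-diethyl tartrate, t-BuOOH, 4 Å sieves, CH2Cl2, −20 °C) gives the (10R,11R)-epoxy alcohol F9. TEMPO/PhI(OAc)2 gives the epoxy aldehyde F10. CrCl2/NiCl2 closure gives the 4α,5β-epoxy-8α-hydroxy lactone F11; chelation of the aldehyde and oxirane oxygens by chromium should give the syn C5/C6 relation, though non-chelated addition would give the anti product. Isobutyrylation gives the 4α,5β-epoxy isobutyrate F12. One equivalent of DMDO then epoxidises only C1–C10, and the route ends at 18.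

Further compounds
F1 | step 10 | methyl (4R,6E,10E)-12-[(tert-butyldimethylsilyl)oxy]-4-hydroxy-6,10-dimethyldodeca-6,10-dien-2-ynoate | COC(=O)C#C[C@H](O)C/C(C)=C/CC/C(C)=C/CO[Si](C)(C)C(C)(C)C
F2 | step 10 | methyl (2Z,4R,6E,10E)-12-[(tert-butyldimethylsilyl)oxy]-4-hydroxy-2-(hydroxymethyl)-3-iodo-6,10-dimethyldodeca-2,6,10-trienoate | COC(=O)/C(CO)=C(\I)[C@H](O)C/C(C)=C/CC/C(C)=C/CO[Si](C)(C)C(C)(C)C
F3 | step 10 | methyl (2Z,4R,6E,10E)-2-(acetoxymethyl)-12-[(tert-butyldimethylsilyl)oxy]-4-hydroxy-3-iodo-6,10-dimethyldodeca-2,6,10-trienoate | COC(=O)/C(COC(C)=O)=C(\I)[C@H](O)C/C(C)=C/CC/C(C)=C/CO[Si](C)(C)C(C)(C)C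
F4 | step 10 | methyl (2Z,4R,6E,10E)-2-(acetoxymethyl)-4,12-dihydroxy-3-iodo-6,10-dimethyldodeca-2,6,10-trienoate | COC(=O)/C(COC(C)=O)=C(\I)[C@H](O)C/C(C)=C/CC/C(C)=C/CO
F5 | step 10 | methyl (2Z,4R,6E,10E)-2-(acetoxymethyl)-4-hydroxy-3-iodo-6,10-dimethyl-12-oxododeca-2,6,10-trienoate | COC(=O)/C(COC(C)=O)=C(\I)[C@H](O)C/C(C)=C/CC/C(C)=C/C=O
F6 | step 10 | 13-acetoxy-8β-hydroxygermacra-1(10)E,4E,7(11)-trien-12,6α-olide (6R,8R) | CC(=O)OCC1=C2[C@H](O)C/C(C)=C/CC/C(C)=C/[C@H]2OC1=O
F7 | step 6 | methyl (4S,6E,10E)-12-[(tert-butyldimethylsilyl)oxy]-4-{[(chloromethoxy)carbonyl]oxy}-6,10-dimethyldodeca-6,10-dien-2-ynoate | COC(=O)C#C[C@@H](OC(=O)OCCl)C/C(C)=C/CC/C(C)=C/CO[Si](C)(C)C(C)(C)C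
F8 | step 6 | methyl (4S)-4-{(2E,6E)-8-[(tert-butyldimethylsilyl)oxy]-2,6-dimethylocta-2,6-dien-1-yl}-5-iodo-2-oxo-4,7-dihydro-1,3-dioxepine-6-carboxylate | COC(=O)C1=C(I)[C@H](C/C(C)=C/CC/C(C)=C/CO[Si](C)(C)C(C)(C)C)OC(=O)OC1
F9 | step 12 | methyl (2Z,4S,6E,10R,11R)-2-(acetoxymethyl)-10,11-epoxy-4,12-dihydroxy-3-iodo-6,10-dimethyldodeca-2,6-dienoate | COC(=O)/C(COC(C)=O)=C(\I)[C@@H](O)C/C(C)=C/CC[C@@]1(C)O[C@@H]1CO
F10 | step 12 | methyl (2Z,4S,6E,10R,11S)-2-(acetoxymethyl)-10,11-epoxy-4-hydroxy-3-iodo-6,10-dimethyl-12-oxododeca-2,6-dienoate | COC(=O)/C(COC(C)=O)=C(\I)[C@@H](O)C/C(C)=C/CC[C@@]1(C)O[C@@H]1C=O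
F11 | step 12 | 13-acetoxy-4α,5β-epoxy-8α-hydroxygermacra-1(10)E,7(11)-dien-12,6α-olide (4R,5R,6S,8S) | CC(=O)OCC1=C2[C@@H](O)C/C(C)=C/CC[C@@]3(C)O[C@@H]3[C@H]2OC1=O
F12 | step 12 | 13-acetoxy-4α,5β-epoxy-8α-(isobutyryloxy)germacra-1(10)E,7(11)-dien-12,6α-olide (4R,5R,6S,8S) | CC(=O)OCC1=C2[C@@H](OC(=O)C(C)C)C/C(C)=C/CC[C@@]3(C)O[C@@H]3[C@H]2OC1=O
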